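**Retrosynthetic overview**

1. Lignan numbering: C7/C8/C9 belong to the 3,5-dimethoxy-4-oxyphenyl (syringyl-type, ArS) half, C7'/C8'/C9' to the guaiacyl (ArG) half, C7''–C9'' to the glycerol chain; ring A = O, C7', C8', C8, C9; ring B = O, C7, C8, C8', C9'. Hedyotol C (24) ⇒ furofuran phenol 16 + L-serine-derived glycerate 17 (Mitsunobu inversion, aryl ketone, chelation-controlled reduction give the erythro side chain).
2. 16 ⇒ diol 14, which holds a temporary 2,5-diaryltetrahydrofuran (ring T = O, C7, C8, C8', C7'); acid moves the ring oxygen, so rings B and A close last.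
3. Ring T ⇒ donor–acceptor cyclopropane 8 (C7', C8', C8) + aldehyde 2 by a strain-driven (3+2) annulation whose ring-closing bond is C7–C8.
4. Enabling feature: the oxygen-bearing benzylic carbon C7' of ring A carries an electron-rich aryl group and sits 1,3 to bridgehead C8 (through C8'), and C8 bears C9, which can be carried as an ester. C7' (donor) and C8 (acceptor, geminal diester) can therefore be stored as the polarized bond of a cyclopropane, and both benzylic C–O bonds can later be re-formed by SN1 etherification.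
5. 8 ⇒ enal 4 + bromomalonate 5 (organocatalytic Michael-initiated ring closure sets C8', from which the other core stereocenters are relayed). Ring order: cyclopropane, ring T, ring B, ring A.

Key step: step 6

Assumption: methyl (S)-3-(benzyloxy)-2-hydroxypropanoate (17), the esterified diazotization product of O-benzyl-L-serine, is treated as a purchasable chiral-pool compound.

**Step 1**
Reactants: 1 syringaldehyde (4-hydroxy-3,5-dimethoxybenzaldehyde)
Product: 2 4-(allyloxy)-3,5-dimethoxybenzaldehyde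
Conditions: allyl bromide, K2CO3, DMF, 60 °C
Reagents that add atoms: allyl bromide, C=CCBr
Why: Williamson ether synthesis on the phenoxide; the allyl ether should tolerate the Lewis acid, hot LiCl and hydride steps and is removable later under neutral conditions.

**Step 2**
Reactants: 3 4-(benzyloxy)-3-methoxybenzaldehyde (O-benzylvanillin)
Product: 4 (E)-3-[4-(benzyloxy)-3-methoxyphenyl]prop-2-enal
Conditions: Ph3P=CHCHO, toluene, 80 °C
Reagents that add atoms: (triphenylphosphoranylidene)acetaldehyde, O=CC=P(c1ccccc1)(c1ccccc1)c1ccccc1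
Why: Wittig olefination with a stabilized formylmethylene ylide should give the E-enal.

**Step 3**
Reactants: 4 (E)-3-[4-(benzyloxy)-3-methoxyphenyl]prop-2-enal; 5 dimethyl bromomalonate
Product: 6 dimethyl (2R,3S)-2-formyl-3-[4-(benzyloxy)-3-methoxyphenyl]cyclopropane-1,1-dicarboxylate (aryl trans to formyl)
Conditions: (S)-α,α-diphenylprolinol trimethylsilyl ether (20 mol%), 2,6-lutidine, CH2Cl2, 0 °C to rt
Reagents that add atoms: none
Why: Iminium-activated Michael addition of the bromomalonate followed by intramolecular enamine alkylation (organocatalytic Michael-initiated ring closure); the bulky diaryl(silyloxy)methyl group of the (S)-catalyst shields one face of the E-iminium ion, which sets C7' and, through the trans ring closure, C8'.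

**Step 4**
Reactants: 6 dimethyl (2R,3S)-2-formyl-3-[4-(benzyloxy)-3-methoxyphenyl]cyclopropane-1,1-dicarboxylate
Product: 7 dimethyl (2R,3S)-2-(hydroxymethyl)-3-[4-(benzyloxy)-3-methoxyphenyl]cyclopropane-1,1-dicarboxylate
Conditions: NaBH4, MeOH/CH2Cl2, −40 °C, AcOH quench
Reagents that add atoms: none
Why: Chemoselective borohydride reduction of the aldehyde in the presence of the esters; low temperature and an acidic quench should prevent lactonization onto the cis ester.

**Step 5**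
Reactants: 7 dimethyl (2R,3S)-2-(hydroxymethyl)-3-[4-(benzyloxy)-3-methoxyphenyl]cyclopropane-1,1-dicarboxylate
Product: 8 dimethyl (2R,3S)-2-{[tert-butyl(diphenyl)silyl]oxymethyl}-3-[4-(benzyloxy)-3-methoxyphenyl]cyclopropane-1,1-dicarboxylate
Conditions: TBDPSCl, imidazole, CH2Cl2, 0 °C
Reagents that add atoms: tert-butyl(chloro)diphenylsilane, CC(C)(C)[Si](Cl)(c1ccccc1)c1ccccc1
Why: Silylation of the primary alcohol gives a robust ether that cannot act as a neighbouring group toward C7' in the next step.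

**Step 6**
Reactants: 8 dimethyl (2R,3S)-2-{[tert-butyl(diphenyl)silyl]oxymethyl}-3-[4-(benzyloxy)-3-methoxyphenyl]cyclopropane-1,1-dicarboxylate; 2 4-(allyloxy)-3,5-dimethoxybenzaldehyde
Product: 10 dimethyl (2R,4R,5R)-2-[4-(allyloxy)-3,5-dimethoxyphenyl]-5-[4-(benzyloxy)-3-methoxyphenyl]-4-{[tert-butyl(diphenyl)silyl]oxymethyl}dihydrofuran-3,3(2H)-dicarboxylate, via oxocarbenium malonate zwitterion 9 (not isolated)
Conditions: 2 (2 equiv), AlCl3 (10 mol%), CH2Cl2, 0 °C to rt
Reagents that add atoms: none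
Why: AlCl3 chelates the geminal diester, the aldehyde oxygen of 2 attacks the benzylic cyclopropane carbon C7' in an SN2-like opening with inversion, and release of ring strain gives the oxocarbenium/malonate zwitterion 9, whose malonate carbon C8 then adds to the oxocarbenium carbon C7. This is the donor–acceptor cyclopropane/aldehyde (3+2) annulation, a reaction type with close precedent for 2-aryl- and 2-aryl-3-alkylcyclopropane-1,1-diesters, including electron-rich tetrahydrofuran lignan systems. The C7–C8 bond closes the five-membered temporary ring T in a 5-(enolexo)-endo-trig aldol-type closure onto the oxocarbenium ion. C7' is set by stereospecific inversion of the cyclopropane center; C7 is set in an envelope transition state with the aryl group of the E-oxocarbenium ion pseudo-equatorial, cis to the C7' aryl group and to the C8' CH2OSi group; C8' is carried over unchanged. The step needs a non-ionizing (stereospecific) opening of a cyclopropane with a very electron-rich donor and 2,5-cis ring closure. A substoichiometric aluminium Lewis acid at low temperature (rather than a triflate salt) and the non-participating silyl ether are chosen to secure this.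

**Step 7**
Reactants: 10 dimethyl (2R,4R,5R)-2-[4-(allyloxy)-3,5-dimethoxyphenyl]-5-[4-(benzyloxy)-3-methoxyphenyl]-4-{[tert-butyl(diphenyl)silyl]oxymethyl}dihydrofuran-3,3(2H)-dicarboxylate
Product: 11 methyl (2S,3S,4R,5R)-2-[4-(allyloxy)-3,5-dimethoxyphenyl]-5-[4-(benzyloxy)-3-methoxyphenyl]-4-{[tert-butyl(diphenyl)silyl]oxymethyl}tetrahydrofuran-3-carboxylate
Conditions: LiCl, H2O, DMSO, 150 °C; then NaOMe (cat.), MeOH, 0 °C to rt
Reagents that add atoms: none
Why: Krapcho dealkoxycarbonylation (chloride SN2 at an ester methyl, then decarboxylation); methoxide equilibrates the remaining ester at C8 to the isomer trans to both flanking cis substituents (C7 aryl and C8' CH2OSi), which fixes C8 under thermodynamic control.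

**Step 8**
Reactants: 11 methyl (2S,3S,4R,5R)-2-[4-(allyloxy)-3,5-dimethoxyphenyl]-5-[4-(benzyloxy)-3-methoxyphenyl]-4-{[tert-butyl(diphenyl)silyl]oxymethyl}tetrahydrofuran-3-carboxylate
Product: 12 [(2S,3R,4R,5R)-2-[4-(allyloxy)-3,5-dimethoxyphenyl]-5-[4-(benzyloxy)-3-methoxyphenyl]-4-{[tert-butyl(diphenyl)silyl]oxymethyl}tetrahydrofuran-3-yl]methanol
Conditions: LiAlH4, THF, 0 °C
Reagents that add atoms: none
Why: Hydride reduction of the ester to the primary alcohol (C9); no stereocenter is touched and the ethers are inert.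

**Step 9**
Reactants: 12 [(2S,3R,4R,5R)-2-[4-(allyloxy)-3,5-dimethoxyphenyl]-5-[4-(benzyloxy)-3-methoxyphenyl]-4-{[tert-butyl(diphenyl)silyl]oxymethyl}tetrahydrofuran-3-yl]methanol
Product: 13 [(2S,3R,4R,5R)-2-[4-(allyloxy)-3,5-dimethoxyphenyl]-5-[4-(benzyloxy)-3-methoxyphenyl]tetrahydrofuran-3,4-diyl]dimethanol
Conditions: Bu4NF, THF, rt
Reagents that add atoms: none
Why: Fluoride-mediated cleavage of the silyl ether frees the C9' hydroxyl.

**Step 10**
Reactants: 13 [(2S,3R,4R,5R)-2-[4-(allyloxy)-3,5-dimethoxyphenyl]-5-[4-(benzyloxy)-3-methoxyphenyl]tetrahydrofuran-3,4-diyl]dimethanol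
Product: 14 4-[(2S,3R,4R,5R)-5-[4-(benzyloxy)-3-methoxyphenyl]-3,4-bis(hydroxymethyl)tetrahydrofuran-2-yl]-2,6-dimethoxyphenol
Conditions: Pd(PPh3)4 (5 mol%), morpholine, THF, rt
Reagents that add atoms: none
Why: Allyl transfer from the aryl allyl ether to morpholine catalysed by zerovalent palladium (Tsuji–Trost reaction) frees the syringyl phenol without touching the benzyl ether.

**Step 11**
Reactants: 14 4-[(2S,3R,4R,5R)-5-[4-(benzyloxy)-3-methoxyphenyl]-3,4-bis(hydroxymethyl)tetrahydrofuran-2-yl]-2,6-dimethoxyphenol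
Product: 16 4-[(1S,3aR,4S,6aR)-4-[4-(benzyloxy)-3-methoxyphenyl]tetrahydro-1H,3H-furo[3,4-c]furan-1-yl]-2,6-dimethoxyphenol, via ring B monocycle 15 (not isolated)
Conditions: (+)-camphorsulfonic acid (10 mol%), 4 Å molecular sieves, CH2Cl2, −20 °C to 0 °C
Reagents that add atoms: none
Why: Acid-catalysed SN1 transetherification of electron-rich benzylic ethers (the reaction type of acid epimerization of 2-aryltetrahydrofuran lignans and of the cyclodehydration of lignan tetraols to furofurans): the p-hydroxyaryl-stabilized C7 cation freed from ring T is captured by the C9' hydroxyl to close ring B (15, aryl trans to both neighbours under reversible control), then the C7' benzylic hydroxyl ionizes and the C9 hydroxyl closes ring A from the convex face, which inverts C7' and places its aryl group exo (kinetic control; the sieves take up the water).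

**Step 12**
Reactants: 17 methyl (2S)-3-(benzyloxy)-2-hydroxypropanoate
Product: 18 (2S)-3-(benzyloxy)-2-hydroxy-N-methoxy-N-methylpropanamide
Conditions: MeNH(OMe)·HCl, i-PrMgCl, THF, −20 °C
Reagents that add atoms: N,O-dimethylhydroxylamine hydrochloride, CNOC.Cl
Why: Aminolysis of the ester by the chloromagnesium amide gives the N-methoxy-N-methylamide without epimerizing the carbinol center.

**Step 13**
Reactants: 16 4-[(1S,3aR,4S,6aR)-4-[4-(benzyloxy)-3-methoxyphenyl]tetrahydro-1H,3H-furo[3,4-c]furan-1-yl]-2,6-dimethoxyphenol; 18 (2S)-3-(benzyloxy)-2-hydroxy-N-methoxy-N-methylpropanamide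
Product: 19 (2R)-3-(benzyloxy)-2-{4-[(1S,3aR,4S,6aR)-4-[4-(benzyloxy)-3-methoxyphenyl]tetrahydro-1H,3H-furo[3,4-c]furan-1-yl]-2,6-dimethoxyphenoxy}-N-methoxy-N-methylpropanamide
Conditions: PPh3, DIAD, toluene, 0 °C to rt
Reagents that add atoms: none
Why: Mitsunobu etherification of the phenol with the secondary α-hydroxy amide proceeds by SN2 inversion, turning the (S)-carbinol into the (R)-aryl ether (C8'') of the target.

**Step 14**
Reactants: 19 (2R)-3-(benzyloxy)-2-{4-[(1S,3aR,4S,6aR)-4-[4-(benzyloxy)-3-methoxyphenyl]tetrahydro-1H,3H-furo[3,4-c]furan-1-yl]-2,6-dimethoxyphenoxy}-N-methoxy-N-methylpropanamide; 20 1-(benzyloxy)-4-bromo-2-methoxybenzene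
Product: 22 (2R)-3-(benzyloxy)-1-[4-(benzyloxy)-3-methoxyphenyl]-2-{4-[(1S,3aR,4S,6aR)-4-[4-(benzyloxy)-3-methoxyphenyl]tetrahydro-1H,3H-furo[3,4-c]furan-1-yl]-2,6-dimethoxyphenoxy}propan-1-one, via aryl Grignard reagent 21 (not isolated)
Conditions: 20, Mg, THF, rt; then 19, THF, 0 °C; aq. NH4Cl
Reagents that add atoms: none
Why: Grignard formation and Weinreb ketone synthesis; the chelated tetrahedral magnesium intermediate prevents over-addition and keeps C8'' from enolizing before work-up.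

**Step 15**
Reactants: 22 (2R)-3-(benzyloxy)-1-[4-(benzyloxy)-3-methoxyphenyl]-2-{4-[(1S,3aR,4S,6aR)-4-[4-(benzyloxy)-3-methoxyphenyl]tetrahydro-1H,3H-furo[3,4-c]furan-1-yl]-2,6-dimethoxyphenoxy}propan-1-one
Product: 23 (1S,2R)-3-(benzyloxy)-1-[4-(benzyloxy)-3-methoxyphenyl]-2-{4-[(1S,3aR,4S,6aR)-4-[4-(benzyloxy)-3-methoxyphenyl]tetrahydro-1H,3H-furo[3,4-c]furan-1-yl]-2,6-dimethoxyphenoxy}propan-1-ol
Conditions: Zn(BH4)2, Et2O, −30 °C
Reagents that add atoms: none
Why: Chelation-controlled hydride reduction of an α-alkoxy ketone: zinc bridges the ketone oxygen and the α-aryloxy oxygen and hydride adds from the side of the small α-hydrogen, which should give the 1,2-anti (erythro, 7''S,8''R) alcohol.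

**Step 16**
Reactants: 23 (1S,2R)-3-(benzyloxy)-1-[4-(benzyloxy)-3-methoxyphenyl]-2-{4-[(1S,3aR,4S,6aR)-4-[4-(benzyloxy)-3-methoxyphenyl]tetrahydro-1H,3H-furo[3,4-c]furan-1-yl]-2,6-dimethoxyphenoxy}propan-1-ol
Product: 24 Hedyotol C
Conditions: H2 (1 atm), Pd/C (10% Pd), EtOAc, rt
Reagents that add atoms: none
Why: Catalytic hydrogenolysis of the three O-benzyl groups; a neutral aprotic solvent and stopping after three equivalents of hydrogen should leave the benzylic C–O bonds of the furofuran and the benzylic alcohol intact.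

**Compound list**

1 | syringaldehyde | COc1cc(C=O)cc(OC)c1O | starting material
2 | 4-(allyloxy)-3,5-dimethoxybenzaldehyde | COc1cc(C=O)cc(OC)c1OCC=C | intermediate
3 | 4-(benzyloxy)-3-methoxybenzaldehyde | COc1cc(C=O)ccc1OCc1ccccc1 | starting material
4 | (E)-3-[4-(benzyloxy)-3-methoxyphenyl]prop-2-enal | COc1cc(/C=C/C=O)ccc1OCc1ccccc1 | intermediate
5 | dimethyl bromomalonate | COC(=O)C(Br)C(=O)OC | starting material
6 | dimethyl (2R,3S)-2-formyl-3-[4-(benzyloxy)-3-methoxyphenyl]cyclopropane-1,1-dicarboxylate | COC(=O)C1(C(=O)OC)[C@H](C=O)[C@H]1c1ccc(OCc2ccccc2)c(OC)c1 | intermediate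
7 | dimethyl (2R,3S)-2-(hydroxymethyl)-3-[4-(benzyloxy)-3-methoxyphenyl]cyclopropane-1,1-dicarboxylate | COC(=O)C1(C(=O)OC)[C@H](CO)[C@H]1c1ccc(OCc2ccccc2)c(OC)c1 | intermediate
8 | dimethyl (2R,3S)-2-{[tert-butyl(diphenyl)silyl]oxymethyl}-3-[4-(benzyloxy)-3-methoxyphenyl]cyclopropane-1,1-dicarboxylate | COC(=O)C1(C(=O)OC)[C@H](CO[Si](c2ccccc2)(c2ccccc2)C(C)(C)C)[C@H]1c1ccc(OCc2ccccc2)c(OC)c1 | intermediate
9 | oxocarbenium malonate zwitterion (ring-opened adduct of 8 and 2) | COC(=O)[C-](C(=O)OC)[C@H](CO[Si](c1ccccc1)(c1ccccc1)C(C)(C)C)[C@H](c1ccc(OCc2ccccc2)c(OC)c1)[O+]=Cc1cc(OC)c(OCC=C)c(OC)c1 | intermediate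
10 | dimethyl (2R,4R,5R)-2-[4-(allyloxy)-3,5-dimethoxyphenyl]-5-[4-(benzyloxy)-3-methoxyphenyl]-4-{[tert-butyl(diphenyl)silyl]oxymethyl}dihydrofuran-3,3(2H)-dicarboxylate | COC(=O)C1(C(=O)OC)[C@H](CO[Si](c2ccccc2)(c2ccccc2)C(C)(C)C)[C@H](c2ccc(OCc3ccccc3)c(OC)c2)O[C@@H]1c1cc(OC)c(OCC=C)c(OC)c1 | intermediate
11 | methyl (2S,3S,4R,5R)-2-[4-(allyloxy)-3,5-dimethoxyphenyl]-5-[4-(benzyloxy)-3-methoxyphenyl]-4-{[tert-butyl(diphenyl)silyl]oxymethyl}tetrahydrofuran-3-carboxylate | COC(=O)[C@H]1[C@H](CO[Si](c2ccccc2)(c2ccccc2)C(C)(C)C)[C@H](c2ccc(OCc3ccccc3)c(OC)c2)O[C@@H]1c1cc(OC)c(OCC=C)c(OC)c1 | intermediate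
12 | [(2S,3R,4R,5R)-2-[4-(allyloxy)-3,5-dimethoxyphenyl]-5-[4-(benzyloxy)-3-methoxyphenyl]-4-{[tert-butyl(diphenyl)silyl]oxymethyl}tetrahydrofuran-3-yl]methanol | OC[C@H]1[C@H](CO[Si](c2ccccc2)(c2ccccc2)C(C)(C)C)[C@H](c2ccc(OCc3ccccc3)c(OC)c2)O[C@@H]1c1cc(OC)c(OCC=C)c(OC)c1 | intermediate
13 | [(2S,3R,4R,5R)-2-[4-(allyloxy)-3,5-dimethoxyphenyl]-5-[4-(benzyloxy)-3-methoxyphenyl]tetrahydrofuran-3,4-diyl]dimethanol | OC[C@H]1[C@H](CO)[C@H](c2ccc(OCc3ccccc3)c(OC)c2)O[C@@H]1c1cc(OC)c(OCC=C)c(OC)c1 | intermediate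
14 | 4-[(2S,3R,4R,5R)-5-[4-(benzyloxy)-3-methoxyphenyl]-3,4-bis(hydroxymethyl)tetrahydrofuran-2-yl]-2,6-dimethoxyphenol | OC[C@H]1[C@H](CO)[C@H](c2ccc(OCc3ccccc3)c(OC)c2)O[C@@H]1c1cc(OC)c(O)c(OC)c1 | intermediate
15 | (R)-[4-(benzyloxy)-3-methoxyphenyl][(3R,4R,5S)-5-(4-hydroxy-3,5-dimethoxyphenyl)-4-(hydroxymethyl)tetrahydrofuran-3-yl]methanol | OC[C@@H]1[C@@H](c2cc(OC)c(O)c(OC)c2)OC[C@@H]1[C@@H](O)c1ccc(OCc2ccccc2)c(OC)c1 | intermediate
16 | 4-[(1S,3aR,4S,6aR)-4-[4-(benzyloxy)-3-methoxyphenyl]tetrahydro-1H,3H-furo[3,4-c]furan-1-yl]-2,6-dimethoxyphenol | COc1cc([C@H]2OC[C@H]3[C@@H]2CO[C@@H]3c2cc(OC)c(O)c(OC)c2)ccc1OCc1ccccc1 | intermediate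
17 | methyl (2S)-3-(benzyloxy)-2-hydroxypropanoate | COC(=O)[C@@H](O)COCc1ccccc1 | starting material
18 | (2S)-3-(benzyloxy)-2-hydroxy-N-methoxy-N-methylpropanamide | CON(C)C(=O)[C@@H](O)COCc1ccccc1 | intermediate
19 | (2R)-3-(benzyloxy)-2-{4-[(1S,3aR,4S,6aR)-4-[4-(benzyloxy)-3-methoxyphenyl]tetrahydro-1H,3H-furo[3,4-c]furan-1-yl]-2,6-dimethoxyphenoxy}-N-methoxy-N-methylpropanamide | COc1cc([C@H]2OC[C@H]3[C@@H]2CO[C@@H]3c2cc(OC)c(O[C@H](COCc4ccccc4)C(=O)N(C)OC)c(OC)c2)ccc1OCc1ccccc1 | intermediate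
20 | 1-(benzyloxy)-4-bromo-2-methoxybenzene | COc1cc(Br)ccc1OCc1ccccc1 | starting material
21 | [4-(benzyloxy)-3-methoxyphenyl]magnesium bromide | COc1cc([Mg]Br)ccc1OCc1ccccc1 | intermediate
22 | (2R)-3-(benzyloxy)-1-[4-(benzyloxy)-3-methoxyphenyl]-2-{4-[(1S,3aR,4S,6aR)-4-[4-(benzyloxy)-3-methoxyphenyl]tetrahydro-1H,3H-furo[3,4-c]furan-1-yl]-2,6-dimethoxyphenoxy}propan-1-one | COc1cc([C@H]2OC[C@H]3[C@@H]2CO[C@@H]3c2cc(OC)c(O[C@H](COCc4ccccc4)C(=O)c4ccc(OCc5ccccc5)c(OC)c4)c(OC)c2)ccc1OCc1ccccc1 | intermediate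
23 | (1S,2R)-3-(benzyloxy)-1-[4-(benzyloxy)-3-methoxyphenyl]-2-{4-[(1S,3aR,4S,6aR)-4-[4-(benzyloxy)-3-methoxyphenyl]tetrahydro-1H,3H-furo[3,4-c]furan-1-yl]-2,6-dimethoxyphenoxy}propan-1-ol | COc1cc([C@H]2OC[C@H]3[C@@H]2CO[C@@H]3c2cc(OC)c(O[C@H](COCc4ccccc4)[C@@H](O)c4ccc(OCc5ccccc5)c(OC)c4)c(OC)c2)ccc1OCc1ccccc1 | intermediate
24 | Hedyotol C | COc1cc([C@H]2OC[C@H]3[C@@H]2CO[C@@H]3c2cc(OC)c(O[C@H](CO)[C@@H](O)c3ccc(O)c(OC)c3)c(OC)c2)ccc1O | target

**Step count and risks**

Total step count: 16. Longest linear sequence: 14 steps (3 to 24 through steps 2–11 and 13–16).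

Steps most likely to fail:

Step 11. The acid that builds the bicycle can re-ionize its two benzylic C–O bonds, so prolonged exposure would epimerize C7 and C7' toward exo/endo mixtures; a benzylic cation can also be captured irreversibly by the other aryl ring (Friedel–Crafts cyclization). The fallback is a stepwise transposition in which no benzylic cation forms on the bicycle. It sets out from 12. Catalytic camphorsulfonic acid opens ring T only on the guaiacyl side (the allyl-etherified trialkoxyphenyl C7–O bond ionizes far more slowly) and the free C9 hydroxyl closes ring A, giving (S)-[4-(allyloxy)-3,5-dimethoxyphenyl]{(3R,4R,5S)-5-[4-(benzyloxy)-3-methoxyphenyl]-4-{[tert-butyl(diphenyl)silyl]oxymethyl}tetrahydrofuran-3-yl}methanol F1. Bu4NF frees the C9' hydroxyl to give (S)-[4-(allyloxy)-3,5-dimethoxyphenyl]{(3R,4R,5S)-5-[4-(benzyloxy)-3-methoxyphenyl]-4-(hydroxymethyl)tetrahydrofuran-3-yl}methanol F2. Mitsunobu cyclodehydration (PPh3, DIAD) activates the primary C9' hydroxyl and lets the C7 oxygen attack with retention at C7, closing ring B to (1S,3aR,4S,6aR)-1-[4-(allyloxy)-3,5-dimethoxyphenyl]-4-[4-(benzyloxy)-3-methoxyphenyl]tetrahydro-1H,3H-furo[3,4-c]furan F3. Pd(PPh3)4 with morpholine removes the allyl group, and the route is rejoined at 16.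

Step 6. The electron-rich cyclopropane may ionize before the aldehyde attacks (racemization and loss of the cis relationships), or the Lewis acid may attack the silyl ether. The fallback makes the same C7–C8 bond by oxidative C–H cyclization instead of annulation. It sets out from 8 and 2. NaBH4 reduces 2 to [4-(allyloxy)-3,5-dimethoxyphenyl]methanol F4. Cu(OTf)2-catalysed SN2 ring opening of 8 by F4 (inversion at C7') gives dimethyl 2-{(1R,2R)-1-{[4-(allyloxy)-3,5-dimethoxybenzyl]oxy}-1-[4-(benzyloxy)-3-methoxyphenyl]-3-{[tert-butyl(diphenyl)silyl]oxy}propan-2-yl}malonate F5. DDQ then abstracts hydride from the electron-rich benzylic CH2 of F5 and the malonate carbon adds to the resulting oxocarbenium ion, closing ring T and rejoining the route at 10.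

Step 13. The 2,6-disubstituted phenol may couple slowly, so that the activated alcohol eliminates or is intercepted by the hydrazide. The fallback replaces the Mitsunobu redox condensation by SN2 displacement of a triflate. It sets out from 17. Tf2O with 2,6-lutidine gives methyl (2S)-3-(benzyloxy)-2-{[(trifluoromethyl)sulfonyl]oxy}propanoate F6. The potassium phenoxide of 16 (K2CO3, MeCN) displaces the triflate with inversion to give methyl (2R)-3-(benzyloxy)-2-{4-[(1S,3aR,4S,6aR)-4-[4-(benzyloxy)-3-methoxyphenyl]tetrahydro-1H,3H-furo[3,4-c]furan-1-yl]-2,6-dimethoxyphenoxy}propanoate F7. Amidation with MeNH(OMe)·HCl and i-PrMgCl converts F7 into 19, where the route is rejoined.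

**Further compounds**

F1 | step 11 | (S)-[4-(allyloxy)-3,5-dimethoxyphenyl]{(3R,4R,5S)-5-[4-(benzyloxy)-3-methoxyphenyl]-4-{[tert-butyl(diphenyl)silyl]oxymethyl}tetrahydrofuran-3-yl}methanol | O[C@H](c1cc(OC)c(OCC=C)c(OC)c1)[C@H]1CO[C@H](c2ccc(OCc3ccccc3)c(OC)c2)[C@H]1CO[Si](c1ccccc1)(c1ccccc1)C(C)(C)C
F2 | step 11 | (S)-[4-(allyloxy)-3,5-dimethoxyphenyl]{(3R,4R,5S)-5-[4-(benzyloxy)-3-methoxyphenyl]-4-(hydroxymethyl)tetrahydrofuran-3-yl}methanol | O[C@H](c1cc(OC)c(OCC=C)c(OC)c1)[C@H]1CO[C@H](c2ccc(OCc3ccccc3)c(OC)c2)[C@H]1CO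
F3 | step 11 | (1S,3aR,4S,6aR)-1-[4-(allyloxy)-3,5-dimethoxyphenyl]-4-[4-(benzyloxy)-3-methoxyphenyl]tetrahydro-1H,3H-furo[3,4-c]furan | COc1cc([C@H]2OC[C@H]3[C@@H]2CO[C@@H]3c2cc(OC)c(OCC=C)c(OC)c2)ccc1OCc1ccccc1
F4 | step 6 | [4-(allyloxy)-3,5-dimethoxyphenyl]methanol | COc1cc(CO)cc(OC)c1OCC=C
F5 | step 6 | dimethyl 2-{(1R,2R)-1-{[4-(allyloxy)-3,5-dimethoxybenzyl]oxy}-1-[4-(benzyloxy)-3-methoxyphenyl]-3-{[tert-butyl(diphenyl)silyl]oxy}propan-2-yl}malonate | COC(=O)C(C(=O)OC)[C@H](CO[Si](c1ccccc1)(c1ccccc1)C(C)(C)C)[C@@H](OCc1cc(OC)c(OCC=C)c(OC)c1)c1ccc(OCc2ccccc2)c(OC)c1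
F6 | step 13 | methyl (2S)-3-(benzyloxy)-2-{[(trifluoromethyl)sulfonyl]oxy}propanoate | COC(=O)[C@@H](OS(=O)(=O)C(F)(F)F)COCc1ccccc1
F7 | step 13 | methyl (2R)-3-(benzyloxy)-2-{4-[(1S,3aR,4S,6aR)-4-[4-(benzyloxy)-3-methoxyphenyl]tetrahydro-1H,3H-furo[3,4-c]furan-1-yl]-2,6-dimethoxyphenoxy}propanoate | COc1cc([C@H]2OC[C@H]3[C@@H]2CO[C@@H]3c2cc(OC)c(O[C@H](COCc4ccccc4)C(=O)OC)c(OC)c2)ccc1OCc1ccccc1
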